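**Plan**
1. Retrosynthesis: the spiro-cyclohexene is cut at C2–C4' and C14–C15' (Diels–Alder; primed atoms = spiro half). This gives a 3-oxo-1,10(14)-dienone with 5β-H ("enone half") and the 5α-H dienophile 8-O-silyl-8β-hydroxydehydrozaluzanin C. The two are C5 epimers of one guaianolide, traced back (lactone O6 → O8, C6 deoxygenated) to isoalantolactone.
2. Enabling feature: in each half a cyclopentenone (C1–C5) is fused to the cycloheptane (C1, C5–C10), with C10 next to C1. This is the retron of a 4-methylcyclohexa-2,5-dienone (ring A) fused to a cyclohexane (ring B, C5–C10). Its photorearrangement makes C1–C5 and breaks C5–C10, so ring B grows from six to seven atoms while ring A shrinks to five.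
3. Forward order: lactone opening and 8-O-silylation; ring A to the 1,4-dien-3-one; photorearrangement (6-6 → 5-7); C6 oxidation; photodeconjugation (C4=C15, C5–H, both epimers); 8-OH-directed reduction at C6; lactone to O6; C10=C14; Saegusa dienone and Diels–Alder (spiro ring); conjugation.
4. Stereochemistry: C7, C8 and (via C10) C1 come from isoalantolactone; C6 from a 1,3-anti reduction directed by the 8β-OH; C5 by separating the two epimers (5α → spiro half, 5β → enone half); C4' from endo addition to the α face of the dienophile; C10 from protonation relayed by the 8β-OH.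

Key step: step 6

Remark: guaiane numbering is used for all compounds (eudesmane precursors carry the same numbers); in the enone half H5 is cis to H6 (5-epi series). It is assumed that step 8 gives both C5 epimers in workable amounts.

Step 1
Reactants: 1 isoalantolactone
Product: 3 8β-(triisopropylsilyloxy)eudesma-4(15),11(13)-dien-12-oic acid, via lithium hydroxy-carboxylate 2 (not isolated)
Conditions: LiOH·H2O, THF/H2O, rt; evaporate; TIPSOTf, 2,6-lutidine, CH2Cl2, 0 °C; K2CO3 (cat.), MeOH/H2O; pH 4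
Reagents that add atoms: lithium hydroxide, [Li+].[OH-]; triisopropylsilyl triflate, CC(C)[Si](C(C)C)(C(C)C)OS(=O)(=O)C(F)(F)F
Why: Saponification opens the cis-fused 8,12-lactone and silylation traps the 8β-oxygen before it can relactonise (the labile silyl ester falls off on carbonate work-up); no stereocentre is touched (lactone hydrolysis, silyl ether formation).

Step 2
Reactants: 3 8β-(triisopropylsilyloxy)eudesma-4(15),11(13)-dien-12-oic acid
Product: 4 methyl 8β-(triisopropylsilyloxy)eudesma-4(15),11(13)-dien-12-oate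
Conditions: MeI, K2CO3, DMF, 0 °C to rt
Reagents that add atoms: iodomethane, CI
Why: SN2 O-alkylation of the carboxylate gives the methyl acrylate ester, which is the form needed for the selective lactonisation in steps 10 and 13.

Step 3
Reactants: 4 methyl 8β-(triisopropylsilyloxy)eudesma-4(15),11(13)-dien-12-oate
Product: 5 methyl 3-hydroxy-8β-(triisopropylsilyloxy)eudesma-4(15),11(13)-dien-12-oate (C3 epimers)
Conditions: SeO2 (cat.), t-BuOOH, CH2Cl2, rt
Reagents that add atoms: tert-butyl hydroperoxide, CC(C)(C)OO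
Why: The ene/[2,3] sequence of the Riley oxidation should hydroxylate the ring methylene C3 next to the exocyclic C4=C15 bond while the electron-poor acrylate stays inert; the C3 configuration is lost in step 4.

Step 4
Reactants: 5 methyl 3-hydroxy-8β-(triisopropylsilyloxy)eudesma-4(15),11(13)-dien-12-oate
Product: 6 methyl 3-oxo-8β-(triisopropylsilyloxy)-5αH-eudesm-11(13)-en-12-oate (C4 epimers)
Conditions: CpRu(PPh3)2Cl (5 mol %), Et3NH·PF6 (10 mol %), dioxane, 100 °C
Reagents that add atoms: none
Why: A ruthenium-hydride 1,3-hydrogen shift should turn the 2-methylene cycloalkanol into the 4-methyl ketone without touching other alkenes (redox isomerisation of an allylic alcohol); C4 becomes sp2 again in step 5.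

Step 5
Reactants: 6 methyl 3-oxo-8β-(triisopropylsilyloxy)-5αH-eudesm-11(13)-en-12-oate
Product: 7 methyl 3-oxo-8β-(triisopropylsilyloxy)eudesma-1,4,11(13)-trien-12-oate
Conditions: IBX (4 equiv), DMSO/PhF, 80 °C
Reagents that add atoms: none
Why: IBX should dehydrogenate the ketone twice through its enols (C4–C5 and C1–C2) to the cross-conjugated 4-methylcyclohexa-2,5-dienone (IBX dehydrogenation of ketones).

Step 6
Reactants: 7 methyl 3-oxo-8β-(triisopropylsilyloxy)eudesma-1,4,11(13)-trien-12-oate
Product: 8 methyl 10α-hydroxy-3-oxo-8β-(triisopropylsilyloxy)-1αH-guaia-4,11(13)-dien-12-oate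
Conditions: hν (medium-pressure Hg, Pyrex), AcOH/H2O 1:1, rt, Ar
Reagents that add atoms: water, O
Why: Excitation of the cross-conjugated dienone should lead to C1–C5 bonding and a bicyclo[3.1.0]hexenone zwitterion (cyclopropane C1–C5–C10, oxyallyl cation over C2–C4) that the acid protonates on oxygen; heterolysis of the cyclopropane bond C5–C10 with capture of the C10 cation by water then leaves the cyclopentenone C1–C5 fused to a seven-membered ring made of the old ring B plus C1. The closest known reaction is the photorearrangement of α-santonin and other 4-methylcyclohexadienones to 10-hydroxy hydroazulenones in aqueous acetic acid. The five-membered ring closes by C1–C5 bond formation across the dienone (a 3-exo closure to the cyclopropane whose C5–C10 bond then breaks); the seven-membered ring is not closed but arises by expansion of the six-membered ring C5–C10. C1 is the stereocentre that is kept: C10 can bridge only toward the face that places its methyl group endo and C9 exo on the cyclopropane, so the 10β-methyl configuration is relayed to 1α-H, while the new C10 carbinol centre (water anti to the breaking bond) is removed in steps 11 and 14. Two selectivities are needed: cleavage of C5–C10 and not C1–C10, which the C4 methyl group secures by stabilising the developing C4=C5 enone, and excitation of the dienone alone, which Pyrex-filtered light secures because the acrylate ester does not absorb it.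

Step 7
Reactants: 8 methyl 10α-hydroxy-3-oxo-8β-(triisopropylsilyloxy)-1αH-guaia-4,11(13)-dien-12-oate
Product: 9 methyl 10α-hydroxy-3,6-dioxo-8β-(triisopropylsilyloxy)-1αH-guaia-4,11(13)-dien-12-oate
Conditions: Rh2(cap)4 (1 mol %), t-BuOOH (aq., 5 equiv), 1,2-dichloroethane, 40 °C
Reagents that add atoms: tert-butyl hydroperoxide, CC(C)(C)OO
Why: The tert-butylperoxy radical should abstract hydrogen from C6, the only allylic methylene of the enone, and the peroxide collapses to the ketone (dirhodium/TBHP allylic oxidation of an enone to an ene-dione).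

Step 8
Reactants: 9 methyl 10α-hydroxy-3,6-dioxo-8β-(triisopropylsilyloxy)-1αH-guaia-4,11(13)-dien-12-oate
Product: 10 methyl 10α-hydroxy-3,6-dioxo-8β-(triisopropylsilyloxy)-1αH,5βH-guaia-4(15),11(13)-dien-12-oate and 11 its 5αH epimer (separated; 10 goes to steps 9–11, 11 to steps 12–14)
Conditions: hν (350 nm), imidazole (5 mol %), MeCN, −20 °C
Reagents that add atoms: none
Why: Proposed new method: n,π* excitation of the C6 carbonyl, whose γ-methyl group C15 is held cis to it across C4=C5, should cause 1,5-hydrogen transfer to a photodienol (C6–OH, C5=C6, C4=C15) that the weak base ketonises at C5, so the double bond leaves conjugation with C6 but stays conjugated with C3; the closest known reaction is the photodeconjugation of β,β-disubstituted enones such as mesityl oxide; protonation of C5 from either face should give both ring-fusion epimers, and both are used.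

Step 9
Reactants: 10 methyl 10α-hydroxy-3,6-dioxo-8β-(triisopropylsilyloxy)-1αH,5βH-guaia-4(15),11(13)-dien-12-oate
Product: 13 methyl 6α,8β,10α-trihydroxy-3-oxo-1αH,5βH-guaia-4(15),11(13)-dien-12-oate, via hydroxy ketone 12 (not isolated)
Conditions: HF·pyridine, pyridine, THF, 0 °C to rt; then Me4NBH(OAc)3, MeCN/AcOH, −30 °C
Reagents that add atoms: none
Why: Fluoride frees the 8β-hydroxyl, which binds the borohydride and delivers hydride to C6 on its own β face through a six-membered chair-like transition state, so the new 6-OH should be α and anti to O8 (Evans–Saksena 1,3-anti reduction); the C3 enone and the acrylate are inert to this reagent.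

Step 10
Reactants: 13 methyl 6α,8β,10α-trihydroxy-3-oxo-1αH,5βH-guaia-4(15),11(13)-dien-12-oate
Product: 15 8β-(tert-butyldimethylsilyloxy)-10α-hydroxy-3-oxo-1αH,5βH-guaia-4(15),11(13)-dien-12,6α-olide, via silyl ether 14 (not isolated)
Conditions: TBSCl (1.05 equiv), imidazole, DMF, −20 °C; then PPTS (cat.), benzene, 50 °C
Reagents that add atoms: tert-butyldimethylsilyl chloride, CC(C)(C)[Si](C)(C)Cl
Why: The 8-OH, flanked by the C9 methylene, should be silylated faster than the 6-OH between two methine carbons (the tertiary 10-OH does not react), and acid then closes the trans-fused γ-lactone from O6 onto the ester (selective silylation, lactonisation).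

Step 11
Reactants: 15 8β-(tert-butyldimethylsilyloxy)-10α-hydroxy-3-oxo-1αH,5βH-guaia-4(15),11(13)-dien-12,6α-olide
Product: 16 8β-(tert-butyldimethylsilyloxy)-3-oxo-1αH,5βH-guaia-4(15),10(14),11(13)-trien-12,6α-olide (5-epi series)
Conditions: SOCl2, pyridine, CH2Cl2, −40 to −20 °C
Reagents that add atoms: none
Why: E2 elimination of the tertiary chlorosulfite by pyridine should take the unhindered methyl hydrogens and give the exocyclic C10=C14 alkene (alcohol dehydration); C1–H is no longer activated because the enone double bond is now exocyclic.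

Step 12
Reactants: 11 methyl 10α-hydroxy-3,6-dioxo-8β-(triisopropylsilyloxy)-1αH,5αH-guaia-4(15),11(13)-dien-12-oate
Product: 18 methyl 6α,8β,10α-trihydroxy-3-oxo-1αH,5αH-guaia-4(15),11(13)-dien-12-oate, via hydroxy ketone 17 (not isolated)
Conditions: HF·pyridine, pyridine, THF, 0 °C to rt; then Me4NBH(OAc)3, MeCN/AcOH, −30 °C
Reagents that add atoms: none
Why: As in step 9, the freed 8β-hydroxyl should deliver hydride to the β face of C6 and give the 6α-alcohol (Evans–Saksena 1,3-anti reduction).

Step 13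
Reactants: 18 methyl 6α,8β,10α-trihydroxy-3-oxo-1αH,5αH-guaia-4(15),11(13)-dien-12-oate
Product: 20 8β-(tert-butyldimethylsilyloxy)-10α-hydroxy-3-oxo-1αH,5αH-guaia-4(15),11(13)-dien-12,6α-olide, via silyl ether 19 (not isolated)
Conditions: TBSCl (1.05 equiv), imidazole, DMF, −20 °C; then PPTS (cat.), benzene, 50 °C
Reagents that add atoms: tert-butyldimethylsilyl chloride, CC(C)(C)[Si](C)(C)Cl
Why: As in step 10, the less hindered 8-OH should be silylated first and O6 then closes the trans-fused lactone (selective silylation, lactonisation).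

Step 14
Reactants: 20 8β-(tert-butyldimethylsilyloxy)-10α-hydroxy-3-oxo-1αH,5αH-guaia-4(15),11(13)-dien-12,6α-olide
Product: 21 8β-(tert-butyldimethylsilyloxy)-3-oxo-1αH,5αH-guaia-4(15),10(14),11(13)-trien-12,6α-olide (8-O-TBS-8β-hydroxydehydrozaluzanin C)
Conditions: SOCl2, pyridine, CH2Cl2, −40 to −20 °C
Reagents that add atoms: none
Why: As in step 11, elimination of the chlorosulfite toward the methyl group should give the exocyclic C10=C14 alkene (alcohol dehydration).

Step 15
Reactants: 16 8β-(tert-butyldimethylsilyloxy)-3-oxo-1αH,5βH-guaia-4(15),10(14),11(13)-trien-12,6α-olide; 21 8β-(tert-butyldimethylsilyloxy)-3-oxo-1αH,5αH-guaia-4(15),10(14),11(13)-trien-12,6α-olide (3 equiv)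
Product: 24 bis-TBS Diels–Alder adduct (spiro C4'; C1=C10 β,γ-enone; 2α-H; 5β-H), via silyl dienol ether 22 (not isolated), via dienone 23 (not isolated)
Conditions: 16, TMSOTf, Et3N, CH2Cl2, −78 to 0 °C; then Pd(OAc)2 (1.1 equiv), 21, MeCN, rt to 35 °C, Ar, dark
Reagents that add atoms: none
Why: Enolisation of 16 can only go toward C2, Pd(II) dehydrogenates the silyl enol ether to the C14=C10–C1=C2 dienone (Saegusa–Ito), and this diene should add across the C4'=C15' enone of 21 (Diels–Alder) with the dienophile carbonyl endo, on the H5 (β) face of the diene away from its C6–C7 ring segment and on the α (H5') face of 21, which sets C2 and the spiro centre C4'; the excess of 21 suppresses self-addition of the diene.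

Step 16
Reactants: 24 bis-TBS Diels–Alder adduct
Product: 26 CNP0397417.1 (target), via diol 25 (not isolated)
Conditions: HF (48 % aq.), MeCN, 0 °C to rt; then TsOH·H2O (10 mol %), CHCl3, rt, Ar
Reagents that add atoms: none
Why: After desilylation, acid-catalysed dienolisation (C3–OH, C2=C3, C1=C10) and γ-protonation should bring the double bond into conjugation as C1=C2; the proton should enter C10 on the β face, relayed by the 1,3-syn 8β-hydroxyl and anti to the C5' branch of the spiro ring, giving 10β-H, and the acidic medium leaves the base-labile C5–H alone (β,γ- to α,β-enone isomerisation).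

**Compound list**
1 | isoalantolactone | C[C@]12CCCC(=C)[C@@H]1C[C@@H]3C(=C)C(=O)O[C@@H]3C2 | starting material
2 | lithium 8β-hydroxyeudesma-4(15),11(13)-dien-12-oate | C[C@]12CCCC(=C)[C@@H]1C[C@H](C(=C)C(=O)[O-])[C@H](O)C2.[Li+] | intermediate
3 | 8β-(triisopropylsilyloxy)eudesma-4(15),11(13)-dien-12-oic acid | C[C@]12CCCC(=C)[C@@H]1C[C@H](C(=C)C(=O)O)[C@H](O[Si](C(C)C)(C(C)C)C(C)C)C2 | intermediate
4 | methyl 8β-(triisopropylsilyloxy)eudesma-4(15),11(13)-dien-12-oate | C[C@]12CCCC(=C)[C@@H]1C[C@H](C(=C)C(=O)OC)[C@H](O[Si](C(C)C)(C(C)C)C(C)C)C2 | intermediate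
5 | methyl 3-hydroxy-8β-(triisopropylsilyloxy)eudesma-4(15),11(13)-dien-12-oate (C3 epimers) | C[C@]12CCC(O)C(=C)[C@@H]1C[C@H](C(=C)C(=O)OC)[C@H](O[Si](C(C)C)(C(C)C)C(C)C)C2 | intermediate
6 | methyl 3-oxo-8β-(triisopropylsilyloxy)-5αH-eudesm-11(13)-en-12-oate (C4 epimers) | C[C@]12CCC(=O)C(C)[C@@H]1C[C@H](C(=C)C(=O)OC)[C@H](O[Si](C(C)C)(C(C)C)C(C)C)C2 | intermediate
7 | methyl 3-oxo-8β-(triisopropylsilyloxy)eudesma-1,4,11(13)-trien-12-oate | C[C@]12C=CC(=O)C(C)=C1C[C@H](C(=C)C(=O)OC)[C@H](O[Si](C(C)C)(C(C)C)C(C)C)C2 | intermediate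
8 | methyl 10α-hydroxy-3-oxo-8β-(triisopropylsilyloxy)-1αH-guaia-4,11(13)-dien-12-oate | CC1=C2C[C@H](C(=C)C(=O)OC)[C@H](O[Si](C(C)C)(C(C)C)C(C)C)C[C@@](C)(O)[C@@H]2CC1=O | intermediate
9 | methyl 10α-hydroxy-3,6-dioxo-8β-(triisopropylsilyloxy)-1αH-guaia-4,11(13)-dien-12-oate | CC1=C2C(=O)[C@H](C(=C)C(=O)OC)[C@H](O[Si](C(C)C)(C(C)C)C(C)C)C[C@@](C)(O)[C@@H]2CC1=O | intermediate
10 | methyl 10α-hydroxy-3,6-dioxo-8β-(triisopropylsilyloxy)-1αH,5βH-guaia-4(15),11(13)-dien-12-oate | C=C1C(=O)C[C@H]2[C@](C)(O)C[C@@H](O[Si](C(C)C)(C(C)C)C(C)C)[C@@H](C(=C)C(=O)OC)C(=O)[C@H]12 | intermediate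
11 | methyl 10α-hydroxy-3,6-dioxo-8β-(triisopropylsilyloxy)-1αH,5αH-guaia-4(15),11(13)-dien-12-oate | C=C1C(=O)C[C@H]2[C@](C)(O)C[C@@H](O[Si](C(C)C)(C(C)C)C(C)C)[C@@H](C(=C)C(=O)OC)C(=O)[C@@H]12 | intermediate
12 | methyl 8β,10α-dihydroxy-3,6-dioxo-1αH,5βH-guaia-4(15),11(13)-dien-12-oate | C=C1C(=O)C[C@H]2[C@](C)(O)C[C@@H](O)[C@@H](C(=C)C(=O)OC)C(=O)[C@H]12 | intermediate
13 | methyl 6α,8β,10α-trihydroxy-3-oxo-1αH,5βH-guaia-4(15),11(13)-dien-12-oate | C=C1C(=O)C[C@H]2[C@](C)(O)C[C@@H](O)[C@@H](C(=C)C(=O)OC)[C@H](O)[C@H]12 | intermediate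
14 | methyl 8β-(tert-butyldimethylsilyloxy)-6α,10α-dihydroxy-3-oxo-1αH,5βH-guaia-4(15),11(13)-dien-12-oate | C=C1C(=O)C[C@H]2[C@](C)(O)C[C@@H](O[Si](C)(C)C(C)(C)C)[C@@H](C(=C)C(=O)OC)[C@H](O)[C@H]12 | intermediate
15 | 8β-(tert-butyldimethylsilyloxy)-10α-hydroxy-3-oxo-1αH,5βH-guaia-4(15),11(13)-dien-12,6α-olide | C=C1C(=O)C[C@H]2[C@](C)(O)C[C@@H](O[Si](C)(C)C(C)(C)C)[C@H]3C(=C)C(=O)O[C@@H]3[C@H]12 | intermediate
16 | 8β-(tert-butyldimethylsilyloxy)-3-oxo-1αH,5βH-guaia-4(15),10(14),11(13)-trien-12,6α-olide | C=C1C(=O)C[C@H]2C(=C)C[C@@H](O[Si](C)(C)C(C)(C)C)[C@H]3C(=C)C(=O)O[C@@H]3[C@H]12 | intermediate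
17 | methyl 8β,10α-dihydroxy-3,6-dioxo-1αH,5αH-guaia-4(15),11(13)-dien-12-oate | C=C1C(=O)C[C@H]2[C@](C)(O)C[C@@H](O)[C@@H](C(=C)C(=O)OC)C(=O)[C@@H]12 | intermediate
18 | methyl 6α,8β,10α-trihydroxy-3-oxo-1αH,5αH-guaia-4(15),11(13)-dien-12-oate | C=C1C(=O)C[C@H]2[C@](C)(O)C[C@@H](O)[C@@H](C(=C)C(=O)OC)[C@H](O)[C@@H]12 | intermediate
19 | methyl 8β-(tert-butyldimethylsilyloxy)-6α,10α-dihydroxy-3-oxo-1αH,5αH-guaia-4(15),11(13)-dien-12-oate | C=C1C(=O)C[C@H]2[C@](C)(O)C[C@@H](O[Si](C)(C)C(C)(C)C)[C@@H](C(=C)C(=O)OC)[C@H](O)[C@@H]12 | intermediate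
20 | 8β-(tert-butyldimethylsilyloxy)-10α-hydroxy-3-oxo-1αH,5αH-guaia-4(15),11(13)-dien-12,6α-olide | C=C1C(=O)C[C@H]2[C@](C)(O)C[C@@H](O[Si](C)(C)C(C)(C)C)[C@H]3C(=C)C(=O)O[C@@H]3[C@@H]12 | intermediate
21 | 8β-(tert-butyldimethylsilyloxy)-3-oxo-1αH,5αH-guaia-4(15),10(14),11(13)-trien-12,6α-olide | C=C1C(=O)C[C@H]2C(=C)C[C@@H](O[Si](C)(C)C(C)(C)C)[C@H]3C(=C)C(=O)O[C@@H]3[C@@H]12 | intermediate
22 | 8β-(tert-butyldimethylsilyloxy)-3-(trimethylsilyloxy)-1αH,5βH-guaia-2,4(15),10(14),11(13)-tetraen-12,6α-olide | C=C1C(O[Si](C)(C)C)=C[C@H]2C(=C)C[C@@H](O[Si](C)(C)C(C)(C)C)[C@H]3C(=C)C(=O)O[C@@H]3[C@H]12 | intermediate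
23 | 8β-(tert-butyldimethylsilyloxy)-3-oxo-5βH-guaia-1,4(15),10(14),11(13)-tetraen-12,6α-olide | C=C1C(=O)C=C2C(=C)C[C@@H](O[Si](C)(C)C(C)(C)C)[C@H]3C(=C)C(=O)O[C@@H]3[C@H]12 | intermediate
24 | bis-TBS Diels–Alder adduct (C2–C4' and C14–C15' bonds, C1=C10, 2α-H) | C=C1C(=O)[C@@H]2C3=C(CC[C@]24C(=O)C[C@H]2C(=C)C[C@@H](O[Si](C)(C)C(C)(C)C)[C@H]5C(=C)C(=O)O[C@@H]5[C@H]24)C[C@@H](O[Si](C)(C)C(C)(C)C)[C@H]2C(=C)C(=O)O[C@@H]2[C@H]13 | intermediate
25 | desilylated Diels–Alder adduct (8β,8'β-diol, C1=C10) | C=C1C(=O)[C@@H]2C3=C(CC[C@]24C(=O)C[C@H]2C(=C)C[C@@H](O)[C@H]5C(=C)C(=O)O[C@@H]5[C@H]24)C[C@@H](O)[C@H]2C(=C)C(=O)O[C@@H]2[C@H]13 | intermediate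
26 | CNP0397417.1 | C=C1C(=O)C2=C3[C@H](CC[C@]24C(=O)C[C@H]2C(=C)C[C@@H](O)[C@H]5C(=C)C(=O)O[C@@H]5[C@H]24)C[C@@H](O)[C@H]2C(=C)C(=O)O[C@@H]2[C@H]13 | target

Total step count: 16. Longest linear sequence: 13 steps (steps 1–11, 15, 16).

**Steps most likely to fail**

Step 8 (Proposed new method). What may go wrong: other photoreactions of the ene-dione compete with γ-hydrogen transfer, or the product is re-conjugated by acid or base before it is reduced. Fallback with known chemistry: from 9, radical bromination of the C15 methyl group (NBS, AIBN, PhCF3, 80 °C; Wohl–Ziegler) would give the 15-bromo ene-dione F1. Zinc dust in THF/AcOH at −10 °C would then form the zinc dienolate of the C6 ketone, and its protonation at C5 (reductive deconjugation of a γ-bromo enone) returns to 10 and 11.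

Step 15. What may go wrong: the diene adds to itself, or the cross-addition shows poor facial or endo/exo selectivity. Fallback: from 16, deprotonation at C2 and selenenylation (LiHMDS, PhSeBr, THF, −78 °C) would give the 2-phenylselanyl ketone F2. Oxidation (H2O2, pyridine, CH2Cl2, 0 °C) and syn-elimination would deliver diene 23 free of palladium and amine, to be combined at once with excess 21 under Et2AlCl at −40 °C; the route is rejoined at 24.

Step 16. What may go wrong: protonation at C10 is poorly face-selective, or over-enolisation epimerises C5. Fallback: from 25, the conjugation is run to completion regardless of selectivity; the 10α-H epimer F3 is separated and returned to the same acid-catalysed dienol equilibrium until it is consumed, rejoining the route at 26.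

**Further compounds**
F1 | step 8 | methyl 15-bromo-10α-hydroxy-3,6-dioxo-8β-(triisopropylsilyloxy)-1αH-guaia-4,11(13)-dien-12-oate | BrCC1=C2C(=O)[C@H](C(=C)C(=O)OC)[C@H](O[Si](C(C)C)(C(C)C)C(C)C)C[C@@](C)(O)[C@@H]2CC1=O
F2 | step 15 | 8β-(tert-butyldimethylsilyloxy)-3-oxo-2-(phenylselanyl)-1αH,5βH-guaia-4(15),10(14),11(13)-trien-12,6α-olide | C=C1C(=O)C([Se]c2ccccc2)[C@H]2C(=C)C[C@@H](O[Si](C)(C)C(C)(C)C)[C@H]3C(=C)C(=O)O[C@@H]3[C@H]12
F3 | step 16 | 10-epimer of the target (10α-H) | C=C1C(=O)C2=C3[C@@H](CC[C@]24C(=O)C[C@H]2C(=C)C[C@@H](O)[C@H]5C(=C)C(=O)O[C@@H]5[C@H]24)C[C@@H](O)[C@H]2C(=C)C(=O)O[C@@H]2[C@H]13
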